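Time was what I compared first, for these flasks, each read at 4.0 min.

    substrate → intermediate (k1 = 0.00583 s⁻¹)
    first nucleophile + intermediate → target (k2 = 0.543 M⁻¹ s⁻¹)
    second nucleophile + intermediate → other capture product (k3 = 0.00932 M⁻¹ s⁻¹)
    intermediate → solvolysis product (k4 = 0.0629 s⁻¹)
    second nucleophile → decomposed reagent (k5 = 0.00606 s⁻¹)
    solid second nucleophile ⇌ second nucleophile, rate k6*(cs6 - [second nucleophile]) while solid is left; crystals form when [second nucleophile] > cs6 (cs6 = 0.11 M, k6 = 0.0703 s⁻¹)

| flask | substrate | first nucleophile | solid second nucleophile | time | remark |
|---|---|---|---|---|---|
| theta | 0.20 M | 0.100 M (in portions, 3, over 2.5 min) | 0.210 M | 4.0 min | first portion at the start, last at 2.5 min |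
| delta | 0.20 M | 0.100 M (fed, over 2.5 min) | 0.210 M | 4.0 min | all else is in the flask from the start; the feed brings no volume worth counting |
| eta | 0.20 M (fed, over 2.5 min) | 0.100 M | 0.210 M | 4.0 min | all else is in the flask from the start; the feed brings no volume worth counting |
| gamma | 0.20 M | 0.100 M | 0.210 M | 4.0 min | everything together at the start |

- given per volume of solution although it is solid: solid second nucleophile
- at the start none of the solid second nucleophile is in solution
- run time (theta): 4.0 min

- the flask with the highest amount of target, in percent of the substrate charged ("all alike" if they lie within 1.5 percentage points) (theta / delta / eta / gamma / all alike)
- final target, as a percentage of the substrate charged, in theta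
- final target, as a percentage of the substrate charged, in delta
- final target, as a percentage of the substrate charged, in eta
- final target, as a percentage of the substrate charged, in gamma

Substrate has a half-life of 2.0 min, while solvolysis by itself halves the intermediate in 0.18 min, much shorter, so I treated the intermediate as shared out as soon as it forms. Capture by the second nucleophile, even at its solubility, goes at 0.001025 s⁻¹, far below solvolysis at 0.0629 s⁻¹, so I dropped it. That left a race between solvolysis and pseudo-first-order capture by the first nucleophile. They tie at the break-even concentration K, the solvolysis constant divided by the capture constant, 0.116 M, and the momentary share going to target is c/(c+K), with c the concentration of first nucleophile.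

In gamma the charge starts below K, giving a share of 46.3%, and capture then lowers c. By first-order decay, gamma spends 0.151 M of substrate in the run. At the starting share that buys 0.0698 M of target, so I took c at half that spending, 0.0651 M, whose share is 36.0%. This gave 0.0542 M of target, or 27.1% of the substrate charged.

The second way integrates the same two-way race in closed form: substrate spent equals target P plus K ln(c₀/(c₀−P)), with c₀ the charge. For my P this asks for 0.145 M, against the 0.151 M from the first-order decay of substrate, a gap of 3.97%. So I trusted the figure, if slightly low.

Eta, by my sum, keeps 0.0789 M of substrate and spends 0.121 M. The same steps give 0.0464 M, or 23.2%, less than my figure for gamma. In theta, the first portion puts less first nucleophile in the flask at the start than gamma has; delta starts with none, and my reckoning stops there without a number for either flask.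

The forecast said gamma would lead, with 19.8% in theta, 18% in delta, 22.6% in eta and 27.3% in gamma, on the grounds that “Solvolysis is the main competitor for the intermediate and the second nucleophile barely matters”.

The simulation gave 19.7% in theta, 19.6% in delta, 22.6% in eta and 27.3% in gamma, so gamma led.

In gamma, target over target plus solvolysis product read 37.4% for the run as a whole, while the first nucleophile remaining at 4.00 min puts the momentary share, through K, at 28.2%. The neighbour is delta with 0.40 M of first nucleophile, a charge above K, and its substrate, in the flask from the start, is spent as in gamma. Taking half that charge as the fed level, 0.200 M, gave a share of 63.3%. Subtracting half the resulting capture left 0.152 M, and so 42.8% of target. That neighbour flask held 43.3% target beside 31.0% solvolysis product at 4.00 min.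

The constants used here were set for the occasion; what happens was integrated by code.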